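## Analysis of the target

Compound 14 is a flavonol. A benzo ring (ring A) is fused to a 4-pyranone (ring C) as a 4H-chromen-4-one, with a 4-methoxyphenyl group (ring B) on C2, hydroxyls on C3, C5 and C7, and a 2-methylbut-3-en-2-yl group on C8. There is no stereocentre, so the problem is purely one of constitution: the side chain must sit on C8 and not on C6, so the ring A oxygen beside the side chain must become O1. The side chain is bonded to the ring through its quaternary carbon, between two oxygen-bearing carbons; direct C-alkylation would give the linear isomer, so a sigmatropic route is needed. The sensitive groups are the terminal vinyl group (no hydrogenolysis, hence no benzyl ethers; strong acid can add the C7 hydroxyl across it), the 4'-methyl ether (no other methyl ethers as protecting groups) and the electron-rich polyphenol. Ring C is at the 3-hydroxy-4-one oxidation level, and a chalcone oxidation is a poor way to reach it because an oxygen at C5 tends to divert that reaction to five-membered ring products. The plan rests on C2: it is one sp2 carbon bonded only to C3 (which carries oxygen), to C1' of ring B and to O1, that is, a carbonyl carbon in disguise. It can therefore come from carbon monoxide 11, placed between the aryl iodide 10 and the alpha-carbon of a ring A ketone 9 that already carries the C3 oxygen and the C8 side chain.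

## Retrosynthetic reasoning

**14 to 12 (O1–C2 and three acetal C–O bonds).** Ring C is opened at O1–C2, which leads back to the 2-oxygenated 1,3-diketone 12. Its only free phenol is the one beside the quaternary carbon, so closure can give only the C8 isomer. The acid that dehydrates the cyclic hemiketal should also remove the three methoxymethyl groups, through the protected flavonol 13. The forward step must be mild enough to leave the vinyl group alone.

**12 to 9, 10 and 11 (C2–C3 and C2–C1').** Both carbon–carbon bonds of the future C2 are cut, so this carbon becomes carbon monoxide 11, ring B becomes the commercial iodide 10, and the enolate partner is ketone 9. This cut is convergent, and it delivers C2, C3 and C4 at their final oxidation levels, so no oxidation is needed once the electron-rich ring system is assembled. A cut at C2–C3 alone (aroyl transfer from an ester) would need an extra acylation step and is kept as the reserve. The forward reaction must acylate the enolate carbon of 9 with the aroylpalladium species made from 10 and 11.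

**9 to 8 to 5 (C–O bond at the omega-carbon, then its acetal).** The C3 oxygen is traced to an alpha-hydroxylation of the methyl ketone 5, through the silyl enol ether 6 and the silyloxy ketone 7 (Rubottom sequence). The new primary alcohol of 8 is capped as the same acetal as the ring oxygens, so one final operation removes all three. The oxidation is placed after the ring A substitution is settled, so that the sensitive alpha-hydroxy ketone is carried through only one further step.

**5 to 4 (two acetal bonds).** The two ring acetals are removed to give the triol 4. The forward step must protect the hydroxyl that is not hydrogen-bonded to the carbonyl and the less hindered of the two that are. The hydroxyl left free is then the one between the acetyl group and the quaternary carbon, which becomes O1.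

**4 to 3 (ring carbon–quaternary carbon bond).** An ortho-(1,1-dimethylallyl)phenol is the retron of an aromatic Claisen shift of a prenyl ether, so 4 goes back to 3. The ether is placed on the oxygen para to the acetyl-bearing carbon. The two ortho carbons of 3 are then equivalent, and the para carbon is blocked, so the shift cannot continue to a para position and deliver a linear prenyl group.

**3 to 1 and 2 (ether O–C bond).** The ether is cut to the commercial ketone 1, which already contains ring A with C4 attached, and the bromide 2. The forward step must alkylate the one hydroxyl of 1 that is not tied to the carbonyl.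

## Alternatives that were turned down

**Alternative 1:** Ring C is disconnected at C4–C4a and O1–C2. In the forward step phloroglucinol A3 and the keto ester A2 are heated without solvent; C-acylation and cyclodehydration give the flavonol 3-benzoate A1.
- For: two components, no protection of ring A, no regiochemical question in the annulation because A3 is symmetric, and the C3 oxygen arrives masked. No transition metal, no strong base and no gas are needed.
- Against: A1 lacks the side chain. It would have to be added to the finished flavone by O7-prenylation and a Claisen shift, where C6 and C8 are both open ortho carbons and nothing in the structure enforces C8. The O7 hydroxyl would also have to be told apart from the O5 and O3 functions. The annulation itself runs above 200 °C on an alpha-acyloxy beta-keto ester, where acyl migration and closure in the coumarin sense compete.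
- Comparison: this route is stronger on step count to the flavonol nucleus and on operational simplicity. The chosen route offers instead a fixed position for the side chain: it is set on 3, where only one outcome exists, and 12 has a single free phenol.

**Alternative 2:** Ring A is built by a Danheiser benzannulation. The cyclobutenone A5 and the siloxyalkyne A6, which carries the 1,1-dimethylallyl group, are heated together. Ring opening to a vinylketene, [2+2] addition, a second ring opening and six-electron closure give the phenol A4.
- For: the three ring A oxygens emerge differentiated (free, silyl, ethyl) and the quaternary group is placed between two of them by construction. No Claisen shift and no selective protection are needed; on this point it is stronger than step 3 of the chosen route.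
- Against: A6 needs a multistep preparation by ester homologation. A4 arrives without the C4 carbon, so a regioselective acylation of a hindered, acid-sensitive arene must follow, and ring C must still be built. The ethyl ether at the future O5 must be cleaved at the end with Lewis acids that also threaten the 4'-methyl ether and the vinyl group.
- Comparison: the benzannulation solves a problem that the commercial ketone 1 already solves, since 1 contains ring A with C4 attached. The chosen route reaches the fully substituted ring A ketone 5 in three steps and removes all protecting groups in one operation.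

**Alternative 3:** Ring C is disconnected at C3–C4. The dialdehyde A8, in which the ring A oxygen is already alkylated by the carbon bearing ring B, is treated with SmI2 A9 (divalent samarium). Ketyl coupling gives the flavan-3,4-diol A7, and a double oxidation would then give the 3,4-dione, which is the keto tautomer of the flavonol.
- For: neutral, mild conditions that tolerate the vinyl group, no strong base at elevated temperature, and both ring C oxygens delivered at once.
- Against: A8 requires O-alkylation of a phenol wedged between the quaternary carbon and a formyl group by a secondary, benzylic, 4-methoxy-substituted electrophile that ionises and eliminates easily. The alpha-aryloxy aldehyde of A8 is the kind of function that A9 cleaves reductively, which would break the O1–C2 bond. The ring A aldehyde is deactivated by three donor oxygens. Three stereocentres are made only to be destroyed, and two oxidation steps follow.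
- Comparison: this route is stronger on mildness of the ring-forming step. The chosen route forms C2, C3 and C4 at the correct oxidation level in one carbon–carbon bond-forming event, from a precursor made by standard phenol chemistry.

Key step: step 6

## Route

Assumption: the commercial hydrate of 1 is dried before use, and carbon monoxide 11 is supplied at about one atmosphere (cylinder, or ex situ generation in a two-chamber vessel).

Step 1
Reactants: 1 2,4,6-trihydroxyacetophenone; 2 prenyl bromide (1-bromo-3-methylbut-2-ene)
Product: 3 1-[2,6-dihydroxy-4-(3-methylbut-2-en-1-yloxy)phenyl]ethan-1-one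
Conditions: K2CO3 (1.1 equiv), 2 (1.0 equiv), acetone, reflux
Reagents that add atoms: none
Why: Williamson ether synthesis; the 4-hydroxyl is the most acidic and the only one not hydrogen-bonded to the carbonyl, so with one equivalent of base its phenoxide should be alkylated at oxygen, and the aprotic medium disfavours C-alkylation.

Step 2
Reactants: 3 1-[2,6-dihydroxy-4-(3-methylbut-2-en-1-yloxy)phenyl]ethan-1-one
Product: 4 1-[2,4,6-trihydroxy-3-(2-methylbut-3-en-2-yl)phenyl]ethan-1-one
Conditions: PhNEt2, 185 °C, argon
Reagents that add atoms: none
Why: Aromatic Claisen rearrangement ([3,3] shift with allyl inversion, then tautomerisation) creates the quaternary benzylic carbon at an ortho position. The two ortho carbons of 3 are equivalent and the para carbon carries the acetyl group, so neither a regioisomer nor a para-shifted linear prenyl product can arise; the basic amine solvent should hold back addition of a flanking hydroxyl to the new vinyl group.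

Step 3
Reactants: 4 1-[2,4,6-trihydroxy-3-(2-methylbut-3-en-2-yl)phenyl]ethan-1-one
Product: 5 1-[2-hydroxy-4,6-bis(methoxymethoxy)-3-(2-methylbut-3-en-2-yl)phenyl]ethan-1-one
Conditions: MOMCl (2.2 equiv), i-Pr2NEt (3 equiv), CH2Cl2, 0 °C to rt
Reagents that add atoms: chloromethyl methyl ether (MOMCl), COCCl
Why: Phenol O-alkylation to the formaldehyde acetal; the 4-hydroxyl is not tied to the carbonyl and should react first, then the unhindered 6-hydroxyl. The 2-hydroxyl, hydrogen-bonded to the carbonyl and flanked by the quaternary carbon, should stay free; the assignment would be checked by NOE contacts between H-5 and both OCH2O groups.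

Step 4
Reactants: 5 1-[2-hydroxy-4,6-bis(methoxymethoxy)-3-(2-methylbut-3-en-2-yl)phenyl]ethan-1-one
Product: 8 2-hydroxy-1-[2-hydroxy-4,6-bis(methoxymethoxy)-3-(2-methylbut-3-en-2-yl)phenyl]ethan-1-one, via the bis(trimethylsilyl) enol ether 6 (not isolated), via the bis(trimethylsilyloxy) ketone 7 (not isolated)
Conditions: LiN(SiMe3)2 (2.5 equiv), THF, −78 °C, then Me3SiCl, to 0 °C; mCPBA (1.05 equiv), CH2Cl2, −20 °C; K2CO3 (cat.), MeOH, 0 °C
Reagents that add atoms: 3-chloroperoxybenzoic acid (mCPBA), OOC(=O)c1cccc(Cl)c1
Why: Rubottom oxidation; the phenoxide–enolate dianion of 5 is silylated at both oxygens to 6, whose electron-rich silyl enol ether should be epoxidised far faster than the monosubstituted vinyl group. The silyloxy epoxide rearranges by silyl shift to 7, and methanolysis removes both silyl groups.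

Step 5
Reactants: 8 2-hydroxy-1-[2-hydroxy-4,6-bis(methoxymethoxy)-3-(2-methylbut-3-en-2-yl)phenyl]ethan-1-one
Product: 9 1-[2-hydroxy-4,6-bis(methoxymethoxy)-3-(2-methylbut-3-en-2-yl)phenyl]-2-(methoxymethoxy)ethan-1-one
Conditions: MOMCl (1.2 equiv), i-Pr2NEt (2 equiv), CH2Cl2, 0 °C to rt
Reagents that add atoms: chloromethyl methyl ether (MOMCl), COCCl
Why: Acetal protection of the primary alcohol; the remaining phenol is the one that step 3 is designed to leave untouched by the same reagent, so the alcohol should react selectively.

Step 6
Reactants: 9 1-[2-hydroxy-4,6-bis(methoxymethoxy)-3-(2-methylbut-3-en-2-yl)phenyl]-2-(methoxymethoxy)ethan-1-one; 10 4-iodoanisole; 11 carbon monoxide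
Product: 12 1-[2-hydroxy-4,6-bis(methoxymethoxy)-3-(2-methylbut-3-en-2-yl)phenyl]-2-(methoxymethoxy)-3-(4-methoxyphenyl)propane-1,3-dione (racemic)
Conditions: NaN(SiMe3)2 (3.1 equiv), THF, 0 °C; then 10 (1.2 equiv), 11 (1 atm), Pd(dba)2 (5 mol %), Xantphos (4,5-bis(diphenylphosphino)-9,9-dimethylxanthene, 6 mol %), 80 °C; aq. NH4Cl
Reagents that add atoms: none
Why: Zerovalent palladium from Pd(dba)2 and Xantphos adds oxidatively to the C–I bond of 10, and 11 inserts into the aryl–palladium bond to give a 4-methoxybenzoylpalladium iodide (divalent palladium). The disodium salt of 9 (phenoxide and ketone enolate) displaces iodide, and reductive elimination from the acyl(enolate)palladium species, helped by the wide bite angle of the ligand, forms the bond to the enolate carbon; with the insertion, this makes both carbon–carbon bonds of the future C2. The more acidic diketone is then deprotonated by the third equivalent of base, which prevents a second acylation and frees the catalyst. The closest known reaction type is the palladium-catalysed carbonylative alpha-arylation of ketones with aryl iodides, which has been applied to 2-hydroxyacetophenones as a flavone synthesis; the acetal oxygen on the enolate carbon is the untested element and makes that carbon comparable in size to the secondary enolates of that chemistry. No ring is closed in this step. The one new stereocentre, the central carbon of the dione, forms without control as a racemate and becomes the sp2 carbon C3 in step 7. The step needs acylation at carbon and not at the phenoxide oxygen, at the nitrogen of the silylamide or at the vinyl group. The ketone has a single alpha position, the phenoxide is wedged between the quaternary carbon and the acyl group, the silylamide is a poor nucleophile for steric reasons and the vinyl group is shielded by the adjacent quaternary carbon; any O-aroyl ester that did form should be carried to the same diketonate by base-induced acyl migration.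

Step 7
Reactants: 12 1-[2-hydroxy-4,6-bis(methoxymethoxy)-3-(2-methylbut-3-en-2-yl)phenyl]-2-(methoxymethoxy)-3-(4-methoxyphenyl)propane-1,3-dione (racemic)
Product: 14 3,5,7-trihydroxy-2-(4-methoxyphenyl)-8-(2-methylbut-3-en-2-yl)-4H-chromen-4-one, via the tris(methoxymethyl) flavonol 13 (not isolated)
Conditions: 3 M HCl, MeOH, 50 °C
Reagents that add atoms: none
Why: Acid-catalysed cyclodehydration, as in flavone formation from 2-hydroxyaryl 1,3-diketones: the single free phenol adds 6-exo-trig to the protonated aryl ketone and dehydration gives 13, after which acetal exchange with the solvent frees the three hydroxyls; the order of the two events does not change the outcome. Only the oxygen beside the quaternary carbon is free in 12, so only the 8-substituted flavonol can form, and a monosubstituted alkene should not be protonated by dilute methanolic acid at this temperature.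

## Compound list

1 | 2,4,6-trihydroxyacetophenone | CC(=O)c1c(O)cc(O)cc1O | starting material
2 | prenyl bromide (1-bromo-3-methylbut-2-ene) | CC(C)=CCBr | starting material
3 | 1-[2,6-dihydroxy-4-(3-methylbut-2-en-1-yloxy)phenyl]ethan-1-one | CC(=O)c1c(O)cc(OCC=C(C)C)cc1O | intermediate
4 | 1-[2,4,6-trihydroxy-3-(2-methylbut-3-en-2-yl)phenyl]ethan-1-one | C=CC(C)(C)c1c(O)cc(O)c(C(C)=O)c1O | intermediate
5 | 1-[2-hydroxy-4,6-bis(methoxymethoxy)-3-(2-methylbut-3-en-2-yl)phenyl]ethan-1-one | C=CC(C)(C)c1c(OCOC)cc(OCOC)c(C(C)=O)c1O | intermediate
6 | trimethyl{1-[4,6-bis(methoxymethoxy)-3-(2-methylbut-3-en-2-yl)-2-(trimethylsilyloxy)phenyl]ethenyloxy}silane | C=CC(C)(C)c1c(OCOC)cc(OCOC)c(C(=C)O[Si](C)(C)C)c1O[Si](C)(C)C | intermediate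
7 | 1-[4,6-bis(methoxymethoxy)-3-(2-methylbut-3-en-2-yl)-2-(trimethylsilyloxy)phenyl]-2-(trimethylsilyloxy)ethan-1-one | C=CC(C)(C)c1c(OCOC)cc(OCOC)c(C(=O)CO[Si](C)(C)C)c1O[Si](C)(C)C | intermediate
8 | 2-hydroxy-1-[2-hydroxy-4,6-bis(methoxymethoxy)-3-(2-methylbut-3-en-2-yl)phenyl]ethan-1-one | C=CC(C)(C)c1c(OCOC)cc(OCOC)c(C(=O)CO)c1O | intermediate
9 | 1-[2-hydroxy-4,6-bis(methoxymethoxy)-3-(2-methylbut-3-en-2-yl)phenyl]-2-(methoxymethoxy)ethan-1-one | C=CC(C)(C)c1c(OCOC)cc(OCOC)c(C(=O)COCOC)c1O | intermediate
10 | 4-iodoanisole | COc1ccc(I)cc1 | starting material
11 | carbon monoxide | [C-]#[O+] | starting material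
12 | 1-[2-hydroxy-4,6-bis(methoxymethoxy)-3-(2-methylbut-3-en-2-yl)phenyl]-2-(methoxymethoxy)-3-(4-methoxyphenyl)propane-1,3-dione (racemic) | C=CC(C)(C)c1c(OCOC)cc(OCOC)c(C(=O)C(OCOC)C(=O)c2ccc(OC)cc2)c1O | intermediate
13 | 3,5,7-tris(methoxymethoxy)-2-(4-methoxyphenyl)-8-(2-methylbut-3-en-2-yl)-4H-chromen-4-one | C=CC(C)(C)c1c(OCOC)cc(OCOC)c2c(=O)c(OCOC)c(-c3ccc(OC)cc3)oc12 | intermediate
14 | 3,5,7-trihydroxy-2-(4-methoxyphenyl)-8-(2-methylbut-3-en-2-yl)-4H-chromen-4-one | C=CC(C)(C)c1c(O)cc(O)c2c(=O)c(O)c(-c3ccc(OC)cc3)oc12 | target

## Step count and least certain steps

Total: 7 steps. Longest linear sequence: 7 steps (1 to 14); 2, 10 and 11 are commercial.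

**Step 6 (key step).** The acylpalladium species may transfer its aroyl group to the silylamide nitrogen, or to the phenoxide oxygen without the subsequent migration. The aryl group may couple directly without uptake of 11. Reductive elimination at a hindered, oxygen-bearing enolate carbon may be slow enough for the catalyst to decompose. The fallback sets out from 9 and returns at 12, and forms only the C2–C3 bond in the key event. The phenol of 9 is acylated with 4-methoxybenzoyl chloride (Et3N, DMAP, CH2Cl2) to 2-[2-(methoxymethoxy)acetyl]-3,5-bis(methoxymethoxy)-6-(2-methylbut-3-en-2-yl)phenyl 4-methoxybenzoate F1. LiN(SiMe3)2 in THF (−78 °C to rt) should then move the aroyl group from oxygen to the enolate carbon (Baker–Venkataraman rearrangement) to give 12.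

**Step 2.** At the temperature of the shift a flanking hydroxyl may add across the new vinyl group (closure to a dihydrofuran), and the allylic ether may ionise with loss of the prenyl unit. The fallback sets out from 3 and returns at 4, and keeps every phenol masked during the shift. Compound 3 is heated in PhNEt2 with N,O-bis(trimethylsilyl)acetamide. The phenols are silylated to 1-[4-(3-methylbut-2-en-1-yloxy)-2,6-bis(trimethylsilyloxy)phenyl]ethan-1-one F2, and the phenol released by the Claisen shift is silylated as it forms. The product is held as 1-[3-(2-methylbut-3-en-2-yl)-2,4,6-tris(trimethylsilyloxy)phenyl]ethan-1-one F3, and methanolysis (K2CO3 cat., MeOH) then gives 4.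

**Step 3.** Discrimination between the two hydroxyls beside the carbonyl may be poor, so that alkylation at the hindered one gives the isomer that would lead to the 6-substituted flavonol. The fallback sets out from 3 and returns at 5, bypassing 4; it makes the two hydroxyls different before the shift instead of after it. One equivalent of MOMCl (i-Pr2NEt, CH2Cl2) on the symmetric diol 3 gives 1-[2-hydroxy-6-(methoxymethoxy)-4-(3-methylbut-2-en-1-yloxy)phenyl]ethan-1-one F4, without ambiguity because the two hydroxyls are equivalent. The Claisen shift (PhNEt2, 185 °C) should then give 1-[2,4-dihydroxy-6-(methoxymethoxy)-3-(2-methylbut-3-en-2-yl)phenyl]ethan-1-one F5. Migration to the carbon between the chelated hydroxyl and the ether oxygen is expected to be preferred, as in 4-allyloxy-2-hydroxyacetophenones; the isomer from migration to the other ortho carbon differs in constitution and would be separated. The only non-chelated hydroxyl of F5 then takes the second acetal (MOMCl, 1.05 equiv) to give 5.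

**Step 4.** The peracid may attack the terminal alkene or the electron-rich ring, and enolisation of the chelated phenoxide ketone may be incomplete. The fallback sets out from 5 and returns at 8 without a peracid or a silyl enol ether. The dipotassium dianion (KN(SiMe3)2, 2.2 equiv, THF, −78 °C) is hydroxylated with 2-(benzenesulfonyl)-3-phenyloxaziridine (Davis oxidation), an oxygen-transfer agent that does not epoxidise isolated alkenes.

**Step 7.** Acid may add the C7 hydroxyl across the vinyl group once that hydroxyl is free, or acetal cleavage may stall before ring closure is complete. The fallback sets out from 12 and returns at 14, with 13 isolated. Ring closure is run under anhydrous conditions (TsOH cat., 4 Å molecular sieves, CH2Cl2, rt) to give 13. The acetals are then cleaved aprotically with Me3SiBr (CH2Cl2, −30 °C, then aqueous work-up).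

## Further compounds

F1 | step 6 | 2-[2-(methoxymethoxy)acetyl]-3,5-bis(methoxymethoxy)-6-(2-methylbut-3-en-2-yl)phenyl 4-methoxybenzoate | C=CC(C)(C)c1c(OCOC)cc(OCOC)c(C(=O)COCOC)c1OC(=O)c1ccc(OC)cc1
F2 | step 2 | 1-[4-(3-methylbut-2-en-1-yloxy)-2,6-bis(trimethylsilyloxy)phenyl]ethan-1-one | CC(=O)c1c(O[Si](C)(C)C)cc(OCC=C(C)C)cc1O[Si](C)(C)C
F3 | step 2 | 1-[3-(2-methylbut-3-en-2-yl)-2,4,6-tris(trimethylsilyloxy)phenyl]ethan-1-one | C=CC(C)(C)c1c(O[Si](C)(C)C)cc(O[Si](C)(C)C)c(C(C)=O)c1O[Si](C)(C)C
F4 | step 3 | 1-[2-hydroxy-6-(methoxymethoxy)-4-(3-methylbut-2-en-1-yloxy)phenyl]ethan-1-one | CC(=O)c1c(O)cc(OCC=C(C)C)cc1OCOC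
F5 | step 3 | 1-[2,4-dihydroxy-6-(methoxymethoxy)-3-(2-methylbut-3-en-2-yl)phenyl]ethan-1-one | C=CC(C)(C)c1c(O)cc(OCOC)c(C(C)=O)c1O
F0 | step 4 | none | none
F0 | step 7 | none | none
A1 | alternative 1 | 5,7-dihydroxy-2-(4-methoxyphenyl)-4-oxo-4H-chromen-3-yl benzoate | COc1ccc(cc1)-c1oc2cc(O)cc(O)c2c(=O)c1OC(=O)c1ccccc1
A2 | alternative 1 | ethyl 2-(benzoyloxy)-3-(4-methoxyphenyl)-3-oxopropanoate (racemic) | CCOC(=O)C(OC(=O)c1ccccc1)C(=O)c1ccc(OC)cc1
A3 | alternative 1 | phloroglucinol (benzene-1,3,5-triol) | Oc1cc(O)cc(O)c1
A4 | alternative 2 | 5-ethoxy-2-(2-methylbut-3-en-2-yl)-3-(triisopropylsilyloxy)phenol | C=CC(C)(C)c1c(O)cc(OCC)cc1O[Si](C(C)C)(C(C)C)C(C)C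
A5 | alternative 2 | 3-ethoxycyclobut-2-en-1-one | CCOC1=CC(=O)C1
A6 | alternative 2 | (3,3-dimethylpent-4-en-1-yn-1-yloxy)triisopropylsilane | C=CC(C)(C)C#CO[Si](C(C)C)(C(C)C)C(C)C
A7 | alternative 3 | 5,7-bis(methoxymethoxy)-2-(4-methoxyphenyl)-8-(2-methylbut-3-en-2-yl)chromane-3,4-diol (racemic mixture of diastereomers) | C=CC(C)(C)c1c(OCOC)cc(OCOC)c2c1OC(c1ccc(OC)cc1)C(O)C2O
A8 | alternative 3 | 2-[2-formyl-3,5-bis(methoxymethoxy)-6-(2-methylbut-3-en-2-yl)phenoxy]-2-(4-methoxyphenyl)acetaldehyde (racemic) | C=CC(C)(C)c1c(OCOC)cc(OCOC)c(C=O)c1OC(C=O)c1ccc(OC)cc1
A9 | alternative 3 | samarium diiodide, SmI2 | I[Sm]I
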